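The side chain is cut at two bonds, C13–CH3 and C14–C15. The feature exploited is the E-trisubstituted alkene C13(CH3)=C14 that lies between the C11–C12 tether on C9 of the ring A/B decalin and the allylic carbinol C15 next to C16 of the butenolide ring. In one operation a terminal alkyne is methylmetalated syn and the alkenyl metal is trapped by an α-alkoxy aldehyde under chelation, which sets the alkene geometry and C15. The precursor is a larixol-derived decalin with silylated C6 and C8 hydroxyls and a but-3-ynyl chain on C9; its partner is (S)-2-(4-methoxybenzyloxy)-3-methylbut-3-enal from prenol. Ring-closing metathesis then builds the butenolide.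

Key step: step 11

Remark: labdane names are used up to compound 7 and the target numbering from step 11 on (chain C11–C15, butenolide C16–C19 with the ring oxygen on C16; the terminal alkyne carbon of 7 is C14); larixol is taken as the commercial larch-resin diterpene.

Step 1
Reactants: 1 larixol, (13S)-labda-8(17),14-diene-6α,13-diol
Product: 2 (13S)-8α,17-epoxylabd-14-ene-6α,13-diol
Conditions: mCPBA (1.1 equiv), CH2Cl2, 0 °C
Reagents that add atoms: 3-chloroperoxybenzoic acid, O=C(OO)c1cccc(Cl)c1
Why: Prilezhaev epoxidation should pick the electron-richer 1,1-disubstituted C8=CH2 alkene over the vinyl group and approach the α face, because the β face is screened by the axial C10 methyl and the equatorial 6α-OH can hydrogen-bond to the peracid, which sets C8.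

Step 2
Reactants: 2 (13S)-8α,17-epoxylabd-14-ene-6α,13-diol
Product: 3 (13S)-labd-14-ene-6α,8α,13-triol
Conditions: LiAlH4, THF, 0 °C to reflux
Reagents that add atoms: none
Why: Hydride opens the spiro-epoxide by SN2 reduction at its unhindered CH2 carbon, so the C8–O bond is untouched and the tertiary 8α-carbinol with an 8β-methyl should result.

Step 3
Reactants: 3 (13S)-labd-14-ene-6α,8α,13-triol
Product: 4 6α,8α-dihydroxy-14,15-dinorlabdan-13-one
Conditions: KMnO4, acetone/H2O, 0 °C to rt
Reagents that add atoms: none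
Why: Permanganate cleavage of a tertiary vinyl carbinol (dihydroxylation, glycol fission, oxidative decarboxylation) is the standard degradation of labdane side chains to the C13 methyl ketone, and the hindered secondary C6–OH and tertiary C8–OH should survive the cold, non-acidic medium.

Step 4
Reactants: 4 6α,8α-dihydroxy-14,15-dinorlabdan-13-one
Product: 5 6α,8α-bis(triethylsilyloxy)-14,15-dinorlabdan-13-one
Conditions: Et3SiOTf (3 equiv), 2,6-lutidine, CH2Cl2, −78 to 0 °C; aq. citric acid work-up
Reagents that add atoms: triethylsilyl trifluoromethanesulfonate, CC[Si](CC)(CC)OS(=O)(=O)C(F)(F)F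
Why: O-Silylation with a silyl triflate and a hindered pyridine base should cap the secondary and the tertiary alcohol faster than the ketone is enolised, and any enol silane is hydrolysed in the mildly acidic work-up while the alkyl silyl ethers stay.

Step 5
Reactants: 5 6α,8α-bis(triethylsilyloxy)-14,15-dinorlabdan-13-one
Product: 7 6α,8α-bis(triethylsilyloxy)-14,15-dinorlabd-13(16)-yne, via enol diethyl phosphate 6 (not isolated)
Conditions: LiN(iPr)2 (1.1 equiv), THF, −78 °C; ClP(O)(OEt)2, −78 °C to rt; LiN(iPr)2 (2.5 equiv), −78 °C to rt; H2O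
Reagents that add atoms: none
Why: Kinetic deprotonation at the methyl group, O-phosphorylation and base-induced elimination of diethyl phosphate (the enol phosphate route from a methyl ketone to a terminal alkyne) should give the acetylide, which is protonated on work-up, and the silyl ethers are inert to the amide base.

Step 6
Reactants: 8 prenol, 3-methylbut-2-en-1-ol
Product: 9 (R)-(3,3-dimethyloxiran-2-yl)methanol
Conditions: Ti(OiPr)4 (5 mol%), D-(−)-diisopropyl tartrate (6 mol%), tBuOOH, 4 Å molecular sieves, CH2Cl2, −20 °C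
Reagents that add atoms: tert-butyl hydroperoxide, CC(C)(C)OO
Why: In the Katsuki–Sharpless asymmetric epoxidation the titanium complex of the D-(−)-tartrate delivers oxygen to the face of the allylic alcohol that gives the 2R epoxide, and any minor enantiomer would later be removed as a diastereomer after the coupling.

Step 7
Reactants: 9 (R)-(3,3-dimethyloxiran-2-yl)methanol
Product: 10 (S)-3-methylbut-3-ene-1,2-diol
Conditions: Ti(OiPr)4 (1.5 equiv), CH2Cl2, rt; aq. tartaric acid work-up
Reagents that add atoms: none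
Why: In this hydroxyl-directed Lewis acid isomerisation of a 3,3-disubstituted 2,3-epoxy alcohol the titanium alkoxide of the C1 hydroxyl activates the epoxide, the tertiary C3–O bond breaks and a methyl proton is lost to give the isopropenyl carbinol, while the C2–O bond is untouched (the descriptor becomes S only through the change of priorities).

Step 8
Reactants: 10 (S)-3-methylbut-3-ene-1,2-diol
Product: 11 (4S)-2-(4-methoxyphenyl)-4-(prop-1-en-2-yl)-1,3-dioxolane (both epimers at the acetal carbon)
Conditions: 4-MeOC6H4CH(OMe)2, pyridinium p-toluenesulfonate (cat.), CH2Cl2, rt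
Reagents that add atoms: 4-methoxybenzaldehyde dimethyl acetal, COc1ccc(C(OC)OC)cc1
Why: Acid-catalysed transacetalisation should tie the 1,2-diol into the five-membered arylidene acetal without touching the stereocentre.

Step 9
Reactants: 11 (4S)-2-(4-methoxyphenyl)-4-(prop-1-en-2-yl)-1,3-dioxolane
Product: 12 (S)-2-(4-methoxybenzyloxy)-3-methylbut-3-en-1-ol
Conditions: iBu2AlH (3 equiv), CH2Cl2, −78 to 0 °C
Reagents that add atoms: none
Why: In this regioselective reductive acetal opening the aluminium hydride binds the less hindered primary oxygen, that C–O bond ionises and hydride reduces the oxocarbenium ion, which should leave the 4-methoxybenzyl group on the secondary oxygen.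

Step 10
Reactants: 12 (S)-2-(4-methoxybenzyloxy)-3-methylbut-3-en-1-ol
Product: 13 (S)-2-(4-methoxybenzyloxy)-3-methylbut-3-enal
Conditions: Dess–Martin periodinane, pyridine, CH2Cl2, 0 °C; short silica plug, used at once
Reagents that add atoms: none
Why: Dess–Martin oxidation works without strong base or acid, so the α-stereocentre and the β,γ-position of the alkene should be kept if the aldehyde is used directly.

Step 11
Reactants: 7 6α,8α-bis(triethylsilyloxy)-14,15-dinorlabd-13(16)-yne; 13 (S)-2-(4-methoxybenzyloxy)-3-methylbut-3-enal; 14 trimethylaluminium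
Product: 17 (13E,15S,16S)-15-hydroxy-16-(4-methoxybenzyloxy) coupling product (isopropenyl terminus; C6/C8 triethylsilyl ethers), via (E)-alkenyldimethylalane 15 (not isolated), via (E)-alkenylzinc chloride 16 (not isolated)
Conditions: Me3Al (2.5 equiv), Cp2ZrCl2 (0.25 equiv), CH2Cl2, 0 °C to rt; volatiles removed in vacuo; CH2Cl2, ZnCl2 (1.1 equiv, in Et2O), 0 °C; 13 (1.5 equiv), −78 to −20 °C; aq. potassium sodium tartrate
Reagents that add atoms: trimethylaluminium, C[Al](C)C
Why: Cp2ZrCl2 and Me3Al form a methylzirconocene–aluminate pair that adds CH3 and metal syn across the terminal alkyne, CH3 to the internal carbon C13 and aluminium to C14 (Negishi zirconium-catalysed carboalumination), so C12 and the metal are trans and the 13E geometry is fixed before the aldehyde is added. ZnCl2 exchanges aluminium for zinc with retention at the sp2 carbon and releases Me2AlCl, and these Lewis acids tie the carbonyl oxygen and the α-ether oxygen of 13 (the later C16–O) into a five-membered chelate to which the alkenyl group is transferred; the closest known reaction type is the chelation-controlled (Cram cyclic model) addition of alkenylzinc or alkenylmagnesium reagents to α-alkoxy aldehydes. No ring is closed. The one new stereocentre, C15, is controlled by C16: in the chelate the isopropenyl group blocks one face of the carbonyl and attack on the other should give the 15S alcohol, syn to the 16S ether. The step needs regioselective syn carbometalation and chelate instead of Felkin–Anh facial selectivity, which are secured by the unbranched terminal alkyne (C12 is a CH2), by the Lewis-basic benzyl-type ether on C16 in non-coordinating CH2Cl2 and by the remote, bulky, non-chelating silyl ethers on C6 and C8. Stripping the excess Me3Al before the aldehyde is added should suppress methyl transfer to C15.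

Step 12
Reactants: 17 (13E,15S,16S)-15-hydroxy-16-(4-methoxybenzyloxy) coupling product
Product: 18 15-O-triethylsilyl ether of 17 (three triethylsilyl ethers at C6/C8/C15; C16–OPMB)
Conditions: Et3SiOTf (1.3 equiv), 2,6-lutidine, CH2Cl2, −78 °C
Reagents that add atoms: triethylsilyl trifluoromethanesulfonate, CC[Si](CC)(CC)OS(=O)(=O)C(F)(F)F
Why: O-Silylation of the only free hydroxyl with a silyl triflate at low temperature should be fast and leaves the 4-methoxybenzyl ether and both alkenes alone.

Step 13
Reactants: 18 15-O-triethylsilyl ether of 17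
Product: 19 (13E,15S,16S)-16-hydroxy-15-(triethylsilyloxy) compound (isopropenyl terminus; C6/C8 triethylsilyl ethers)
Conditions: DDQ (1.5 equiv), CH2Cl2/pH 7 phosphate buffer, 0 °C
Reagents that add atoms: none
Why: Oxidative cleavage of the electron-rich 4-methoxybenzyl ether by DDQ (hydride abstraction, then hydrolysis of the oxocarbenium ion) under buffered conditions should free only the C16 hydroxyl and keep the silyl ethers.

Step 14
Reactants: 19 (13E,15S,16S)-16-hydroxy-15-(triethylsilyloxy) compound
Product: 20 C16 acrylate of 19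
Conditions: acryloyl chloride, iPr2NEt, DMAP (cat.), CH2Cl2, −20 to 0 °C
Reagents that add atoms: acryloyl chloride, C=CC(Cl)=O
Why: O-Acylation of the single free secondary alcohol with an acid chloride and amine base should proceed without silyl migration because no alkoxide is formed.

Step 15
Reactants: 20 C16 acrylate of 19
Product: 21 tris(triethylsilyl) ether of the target (4-methylfuran-2(5H)-one ring closed; silyl ethers at C6/C8/C15)
Conditions: second-generation Grubbs catalyst (H2IMes)(PCy3)Cl2Ru=CHPh (10 mol%), CH2Cl2 (5 mM), 40 °C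
Reagents that add atoms: none
Why: Ring-closing metathesis of the acrylate with the adjacent 1,1-disubstituted alkene should close the five-membered unsaturated lactone with loss of ethylene, the ring enforcing the cis C17=C18 bond, while the trisubstituted C13=C14 alkene is shielded by the neighbouring C15 silyl ether and C16 is not touched.

Step 16
Reactants: 21 tris(triethylsilyl) ether of the target
Product: 22 target, (5S)-5-[(1S,2E)-1-hydroxy-3-methyl-5-(6α,8α-dihydroxy decalin C9-yl)pent-2-enyl]-4-methylfuran-2(5H)-one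
Conditions: HF·pyridine, pyridine, THF, 0 °C to rt
Reagents that add atoms: none
Why: Fluoride-driven Si–O cleavage in a pyridine-buffered acidic medium should remove the two secondary and the tertiary triethylsilyl group, and it avoids basic fluoride, which could deprotonate C16 of the butenolide or trigger retro-aldol loss of the C15 carbinol.

Compound list
1 | larixol, (13S)-labda-8(17),14-diene-6α,13-diol | C=C[C@@](C)(O)CC[C@@H]1[C@@]2(C)CCCC(C)(C)[C@@H]2[C@@H](O)CC1=C | starting material
2 | (13S)-8α,17-epoxylabd-14-ene-6α,13-diol | C=C[C@@](C)(O)CC[C@@H]1[C@@]2(C)CCCC(C)(C)[C@@H]2[C@@H](O)C[C@]13CO3 | intermediate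
3 | (13S)-labd-14-ene-6α,8α,13-triol | C=C[C@@](C)(O)CC[C@@H]1[C@@]2(C)CCCC(C)(C)[C@@H]2[C@@H](O)C[C@@]1(C)O | intermediate
4 | 6α,8α-dihydroxy-14,15-dinorlabdan-13-one | CC(=O)CC[C@@H]1[C@@]2(C)CCCC(C)(C)[C@@H]2[C@@H](O)C[C@@]1(C)O | intermediate
5 | 6α,8α-bis(triethylsilyloxy)-14,15-dinorlabdan-13-one | CC(=O)CC[C@@H]1[C@@]2(C)CCCC(C)(C)[C@@H]2[C@@H](O[Si](CC)(CC)CC)C[C@@]1(C)O[Si](CC)(CC)CC | intermediate
6 | terminal enol diethyl phosphate of 5 | C=C(OP(=O)(OCC)OCC)CC[C@@H]1[C@@]2(C)CCCC(C)(C)[C@@H]2[C@@H](O[Si](CC)(CC)CC)C[C@@]1(C)O[Si](CC)(CC)CC | intermediate (not isolated)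
7 | 6α,8α-bis(triethylsilyloxy)-14,15-dinorlabd-13(16)-yne | C#CCC[C@@H]1[C@@]2(C)CCCC(C)(C)[C@@H]2[C@@H](O[Si](CC)(CC)CC)C[C@@]1(C)O[Si](CC)(CC)CC | intermediate
8 | prenol | CC(C)=CCO | starting material
9 | (R)-(3,3-dimethyloxiran-2-yl)methanol | OC[C@H]1OC1(C)C | intermediate
10 | (S)-3-methylbut-3-ene-1,2-diol | OC[C@@H](O)C(C)=C | intermediate
11 | (4S)-2-(4-methoxyphenyl)-4-(prop-1-en-2-yl)-1,3-dioxolane | C=C(C)[C@H]1COC(c2ccc(OC)cc2)O1 | intermediate
12 | (S)-2-(4-methoxybenzyloxy)-3-methylbut-3-en-1-ol | OC[C@@H](OCc1ccc(OC)cc1)C(C)=C | intermediate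
13 | (S)-2-(4-methoxybenzyloxy)-3-methylbut-3-enal | O=C[C@@H](OCc1ccc(OC)cc1)C(C)=C | intermediate
14 | trimethylaluminium | C[Al](C)C | starting material
15 | (E)-alkenyldimethylalane (Me2Al on C14, CH3 on C13) | C[Al](C)/C=C(\C)CC[C@@H]1[C@@]2(C)CCCC(C)(C)[C@@H]2[C@@H](O[Si](CC)(CC)CC)C[C@@]1(C)O[Si](CC)(CC)CC | intermediate (not isolated)
16 | (E)-alkenylzinc chloride | Cl[Zn]/C=C(\C)CC[C@@H]1[C@@]2(C)CCCC(C)(C)[C@@H]2[C@@H](O[Si](CC)(CC)CC)C[C@@]1(C)O[Si](CC)(CC)CC | intermediate (not isolated)
17 | (13E,15S,16S)-15-hydroxy-16-(4-methoxybenzyloxy) coupling product | C=C(C)[C@H](OCc1ccc(OC)cc1)[C@@H](O)/C=C(\C)CC[C@@H]1[C@@]2(C)CCCC(C)(C)[C@@H]2[C@@H](O[Si](CC)(CC)CC)C[C@@]1(C)O[Si](CC)(CC)CC | intermediate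
18 | 15-O-triethylsilyl ether of 17 | C=C(C)[C@H](OCc1ccc(OC)cc1)[C@@H](O[Si](CC)(CC)CC)/C=C(\C)CC[C@@H]1[C@@]2(C)CCCC(C)(C)[C@@H]2[C@@H](O[Si](CC)(CC)CC)C[C@@]1(C)O[Si](CC)(CC)CC | intermediate
19 | (13E,15S,16S)-16-hydroxy-15-(triethylsilyloxy) compound | C=C(C)[C@H](O)[C@@H](O[Si](CC)(CC)CC)/C=C(\C)CC[C@@H]1[C@@]2(C)CCCC(C)(C)[C@@H]2[C@@H](O[Si](CC)(CC)CC)C[C@@]1(C)O[Si](CC)(CC)CC | intermediate
20 | C16 acrylate of 19 | C=C(C)[C@H](OC(=O)C=C)[C@@H](O[Si](CC)(CC)CC)/C=C(\C)CC[C@@H]1[C@@]2(C)CCCC(C)(C)[C@@H]2[C@@H](O[Si](CC)(CC)CC)C[C@@]1(C)O[Si](CC)(CC)CC | intermediate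
21 | tris(triethylsilyl) ether of the target | CC1=CC(=O)O[C@@H]1[C@@H](O[Si](CC)(CC)CC)/C=C(\C)CC[C@@H]1[C@@]2(C)CCCC(C)(C)[C@@H]2[C@@H](O[Si](CC)(CC)CC)C[C@@]1(C)O[Si](CC)(CC)CC | intermediate
22 | target, (13E,15S,16S)-6α,8α,15-trihydroxy butenolide | CC1=CC(=O)O[C@@H]1[C@@H](O)/C=C(\C)CC[C@@H]1[C@@]2(C)CCCC(C)(C)[C@@H]2[C@@H](O)C[C@@]1(C)O | target

Total step count: 16 (five to the alkyne, five to the aldehyde, one union, five to the target).
Longest linear sequence: 11 steps (steps 1–5 and 11–16 from larixol; equally steps 6–16 from prenol).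

Steps most likely to fail, riskiest first

Step 11. The addition may follow the Felkin–Anh path instead of the chelate (poor facial selectivity at C15), methyl may be transferred from aluminium in place of the alkenyl group, or the Lewis acids may enolise the aldehyde and move its alkene into conjugation. The fallback sets out from 7 and comes back at 17. The same methylalumination (via 15) would be quenched with I2 in THF at −30 °C to give the (E)-vinyl iodide F1, which is isolated. Lithium–iodine exchange (tBuLi, 2 equiv, Et2O, −78 °C) would give the alkenyllithium F2, and MgBr2·OEt2 would turn it into the alkenylmagnesium bromide F3. Addition of F3 to 13, precomplexed with MgBr2·OEt2 in CH2Cl2 at −78 °C, is the classical magnesium-chelate addition to an α-alkoxy aldehyde and should give 17 without aluminium methyl groups present.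

Step 15. The ruthenium carbene on the acrylate may close onto the C13=C14 alkene (six-membered lactone with excision of the decalin), or closure of the strained trisubstituted five-membered ring may stall. The fallback sets out from 19 and comes back at 21 without metathesis. Hydroformylation of 19 (Rh(acac)(CO)2, PPh3, CO/H2, toluene, 70 °C) should touch only the 1,1-disubstituted alkene and give the linear aldehyde F4, which closes onto the C16 hydroxyl to the lactol F5. Oxidation (TEMPO, PhI(OAc)2, CH2Cl2) would give the saturated γ-lactone F6. Enolisation (LiN(iPr)2, THF, −78 °C) and PhSeCl would give the α-phenylselanyl lactone F7. H2O2 with pyridine would oxidise it to the selenoxide F8, whose syn elimination towards C17–H gives the butenolide 21.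

Step 4. Under the Lewis-acidic silylation the δ-hydroxy ketone may cyclise onto C13 (hemiketal, then dehydration to the cyclic enol ether), or the ketone may be enol-silylated. The fallback sets out from 1 and comes back at 7, so that the C8 carbinol and the C13 ketone never coexist.
- KMnO4 cleavage of larixol itself would give the hydroxy enone F9.
- Et3SiCl and imidazole in DMF would give its silyl ether F10.
- The enol phosphate sequence of step 5 would lead via the enol phosphate F11 to the enyne F12.
- mCPBA (CH2Cl2, 0 °C) should attack the exocyclic alkene from the α face, opposite the axial C10 methyl, and leave the alkyne, giving the epoxide F13.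
- LiEt3BH (THF, 0 °C) would open it to the tertiary alcohol F14.
- Et3SiOTf and 2,6-lutidine would then give 7.

Further compounds
F1 | step 11 | (E)-vinyl iodide of the bis-silylated decalin | I/C=C(\C)CC[C@@H]1[C@@]2(C)CCCC(C)(C)[C@@H]2[C@@H](O[Si](CC)(CC)CC)C[C@@]1(C)O[Si](CC)(CC)CC
F2 | step 11 | (E)-alkenyllithium | [Li]/C=C(\C)CC[C@@H]1[C@@]2(C)CCCC(C)(C)[C@@H]2[C@@H](O[Si](CC)(CC)CC)C[C@@]1(C)O[Si](CC)(CC)CC
F3 | step 11 | (E)-alkenylmagnesium bromide | Br[Mg]/C=C(\C)CC[C@@H]1[C@@]2(C)CCCC(C)(C)[C@@H]2[C@@H](O[Si](CC)(CC)CC)C[C@@]1(C)O[Si](CC)(CC)CC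
F4 | step 15 | linear C19 aldehyde with free C16 hydroxyl | O=CCC(C)[C@H](O)[C@@H](O[Si](CC)(CC)CC)/C=C(\C)CC[C@@H]1[C@@]2(C)CCCC(C)(C)[C@@H]2[C@@H](O[Si](CC)(CC)CC)C[C@@]1(C)O[Si](CC)(CC)CC
F5 | step 15 | lactol (2-hydroxy-4-methyltetrahydrofuran ring) | CC1CC(O)O[C@@H]1[C@@H](O[Si](CC)(CC)CC)/C=C(\C)CC[C@@H]1[C@@]2(C)CCCC(C)(C)[C@@H]2[C@@H](O[Si](CC)(CC)CC)C[C@@]1(C)O[Si](CC)(CC)CC
F6 | step 15 | saturated γ-lactone | CC1CC(=O)O[C@@H]1[C@@H](O[Si](CC)(CC)CC)/C=C(\C)CC[C@@H]1[C@@]2(C)CCCC(C)(C)[C@@H]2[C@@H](O[Si](CC)(CC)CC)C[C@@]1(C)O[Si](CC)(CC)CC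
F7 | step 15 | α-phenylselanyl lactone | CC1C([Se]c2ccccc2)C(=O)O[C@@H]1[C@@H](O[Si](CC)(CC)CC)/C=C(\C)CC[C@@H]1[C@@]2(C)CCCC(C)(C)[C@@H]2[C@@H](O[Si](CC)(CC)CC)C[C@@]1(C)O[Si](CC)(CC)CC
F8 | step 15 | selenoxide of F7 | CC1C([Se](=O)c2ccccc2)C(=O)O[C@@H]1[C@@H](O[Si](CC)(CC)CC)/C=C(\C)CC[C@@H]1[C@@]2(C)CCCC(C)(C)[C@@H]2[C@@H](O[Si](CC)(CC)CC)C[C@@]1(C)O[Si](CC)(CC)CC
F9 | step 4 | 6α-hydroxy-14,15-dinorlabd-8(17)-en-13-one | CC(=O)CC[C@@H]1[C@@]2(C)CCCC(C)(C)[C@@H]2[C@@H](O)CC1=C
F10 | step 4 | 6α-(triethylsilyloxy)-14,15-dinorlabd-8(17)-en-13-one | CC(=O)CC[C@@H]1[C@@]2(C)CCCC(C)(C)[C@@H]2[C@@H](O[Si](CC)(CC)CC)CC1=C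
F11 | step 4 | terminal enol diethyl phosphate of F10 | C=C(OP(=O)(OCC)OCC)CC[C@@H]1[C@@]2(C)CCCC(C)(C)[C@@H]2[C@@H](O[Si](CC)(CC)CC)CC1=C
F12 | step 4 | 6α-(triethylsilyloxy)-14,15-dinorlabd-8(17)-en-13(16)-yne | C#CCC[C@@H]1[C@@]2(C)CCCC(C)(C)[C@@H]2[C@@H](O[Si](CC)(CC)CC)CC1=C
F13 | step 4 | 8α,17-epoxy-6α-(triethylsilyloxy)-14,15-dinorlabd-13(16)-yne | C#CCC[C@@H]1[C@@]2(C)CCCC(C)(C)[C@@H]2[C@@H](O[Si](CC)(CC)CC)C[C@]13CO3
F14 | step 4 | 6α-(triethylsilyloxy)-14,15-dinorlabd-13(16)-yn-8α-ol | C#CCC[C@@H]1[C@@]2(C)CCCC(C)(C)[C@@H]2[C@@H](O[Si](CC)(CC)CC)C[C@@]1(C)O
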